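All runs were generated by integration with constants of no real substance, and the scatter is random.

- I started from the leftover of the noon run: its target fell from 127.8 mM at 11 min to 115.6 mM at 16 min, so something was taking target away.

| setting | summer | noon | midnight | spring |
|---|---|---|---|---|
| substrate | 150 mM | 150 mM | 150 mM | 60.0 mM |
| free catalyst | 15.0 mM | 45.0 mM | 15.0 mM | 15.0 mM |
| target |  |  | 75.0 mM |  |
| time |  |  |  | 16 min |

| summer run: time / min | summer run: [target] / mM | noon run: time / min | noon run: [target] / mM | midnight run: time / min | midnight run: [target] / mM |
|---|---|---|---|---|---|
| 1.2 | 13.6 | 1.2 | 40.1 | 1.2 | 87.2 |
| 3.7 | 40.8 | 3.7 | 106.4 | 3.7 | 109.9 |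
| 7.1 | 71.4 | 7.1 | 132.7 | 7.1 | 137.8 |
| 11 | 100.9 | 11 | 127.8 | 11 | 160.8 |
| 16 | 119.2 | 16 | 115.6 | 16 | 174.1 |

(standard deviation of a reading: 0.4 mM)

- the power of [free catalyst] that the first rate follows, about the charge of the summer run; measure it at two percent of substrate made into target
- target in the spring run at 16 min, as a share of the substrate charged

- Overall: substrate -> target, with free catalyst as catalyst.
- Constant volume, constant temperature.
- The analysis sees a species whether free or bound.
- An order is taken over about fifteen percent of the charge, up and down.

- From that fall I read the share of target lost per minute, 0.0201 /min, the loss constant. I assumed that it also held at the 15.0 mM of free catalyst in the spring run, although I had read it at 45.0 mM.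
- At the first reading, the noon run stood at 2.95 times the summer run, with catalyst up by a factor of 3.00, so I put the power of [free catalyst] at 0.984.
- The summer run began at 11.3 mM/min. If that rate stayed zero order in [substrate], the spring charge would be used by 5.29 min, well before 16 min.
- The average target would then be made at half that time and would decay for the remainder, leaving 76.5 %.
- The weak link was the steady rate. Between 11 min and 16 min the summer run gained 3.66 mM/min, and adding back the loss on its target gave a making rate of 5.87 mM/min.
- That is about half the first rate, at a [substrate] I reckoned as 25.0 mM. This gave a bend concentration of 23.3 mM, and it moved the average making time to 4.70 min. I committed to 79.7 %.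
- The forecast gave a power of 1 (0.9 to 1.12) and 84 % (77 % to 90 %), above my share, saying: “About 4–5 mM of target is lost, leaving about 50 mM, or about 84%.”

- The flask gave a power of 1.0 and 78.6 % of the spring charge as target at 16 min.

    free catalyst + substrate ⇌ catalyst-substrate complex, settled at all times (98.80 /M)
    catalyst-substrate complex → target + free catalyst (0.8400 /min)
    target → decomposed product (0.01956 /min)
    free catalyst + substrate → spent catalyst + substrate (1.290 /M/min)

- Turning free catalyst into spent catalyst made no difference to that share. At 0.0201 /min, and reckoning as if the whole spring charge had turned, that share means the average target in the spring run had stood for 12.0 min, so on average it was made at 4.00 min. On the 75.0 mM of added target in the midnight run, the same constant takes 1.51 mM/min; set against the first rate of 11.3 mM/min read in the summer run, this gives a reckoned ratio of 0.867. Against the summer run, the rate ratio of the midnight run stands at 0.87.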